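The route rests on cutting ring A (C5 to C8) of the C-methylated flavone half away from its pyranone ring C. That ring carries OH at C5, CH3 at C6, OCH3 at C7 and H at C8. This is the pattern produced when a vinylketene combines with 1-methoxypropyne. One operation (Wolff shift, [2+2] addition, 4π opening, 6π closure, enolisation) builds ring A as a single regioisomer, with the C5 phenol free and O7 already methylated. The precursor is a 4-pyranone with a diazoacetyl group at C2 and ring B at C6. Ring B (4′-OCH3) is already bonded through C3′ to C8″ of tri-O-benzylapigenin.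

Key step: step 9

Remark on the chemistry: the target has no stereocentre and its 3′–8″ axis carries no descriptor, so axial chirality is not controlled. Locants: unprimed = methylated flavone (rings A and C; C4a and C8a are the fusion carbons), ′ = ring B, ″ = apigenin chromenone, ‴ = its 4-oxygenated phenyl ring.

Step 1
Reactants: 1 apigenin
Product: 2 5,7,4′-tri-O-benzylapigenin
Conditions: BnBr (4.5 equiv), K2CO3, DMF, 80 °C
Reagents that add atoms: benzyl bromide, BrCc1ccccc1
Why: Williamson ether synthesis, in which excess halide and heat in DMF also alkylate the hydrogen-bonded 5-OH, so that no acidic phenol remains for the later diazomethane and ketene stages and ring A is prepared for C8-selective iodination.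

Step 2
Reactants: 2 5,7,4′-tri-O-benzylapigenin
Product: 3 8-iodo-5,7,4′-tri-O-benzylapigenin
Conditions: I2, AgO2CCF3, CH2Cl2, 0 °C to rt, dark
Reagents that add atoms: iodine, II
Why: Electrophilic aromatic iodination by the acyl hypoiodite formed in situ, which in fully O-alkylated 5,7-dioxygenated flavones goes to ring A at C8 because C6 is shielded by two flanking benzyloxy groups and the 4-benzyloxyphenyl ring is deactivated by conjugation with the pyranone carbonyl.

Step 3
Reactants: 4 3-bromo-4-methoxyacetophenone; 5 ethyl acetate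
Product: 6 1-(3-bromo-4-methoxyphenyl)butane-1,3-dione
Conditions: NaH, THF, reflux; then 1 M HCl
Reagents that add atoms: none
Why: Crossed Claisen condensation of the aryl methyl ketone enolate with ethyl acetate, pulled forward by irreversible deprotonation of the 1,3-diketone that forms.

Step 4
Reactants: 6 1-(3-bromo-4-methoxyphenyl)butane-1,3-dione; 7 diethyl oxalate
Product: 9 ethyl 6-(3-bromo-4-methoxyphenyl)-4-oxo-4H-pyran-2-carboxylate, via triketo ester 8 (not isolated)
Conditions: NaOEt, EtOH, 0 to 60 °C; then conc. HCl, EtOH, reflux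
Reagents that add atoms: none
Why: Claisen condensation with the non-enolisable oxalate at the terminal CH3 of the diketone (acylation at the central carbon is reversible, that at CH3 ends in a stable bis-enolate), followed by acid-catalysed cyclodehydration of the 1,3,5-tricarbonyl chain, the classical entry to 6-aryl-4-pyranone-2-carboxylates, with ethanol as solvent keeping the ester intact.

Step 5
Reactants: 9 ethyl 6-(3-bromo-4-methoxyphenyl)-4-oxo-4H-pyran-2-carboxylate
Product: 10 ethyl 6-[4-methoxy-3-(4,4,5,5-tetramethyl-1,3,2-dioxaborolan-2-yl)phenyl]-4-oxo-4H-pyran-2-carboxylate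
Conditions: B2pin2, PdCl2(dppf), KOAc, dioxane, 90 °C
Reagents that add atoms: bis(pinacolato)diboron, CC1(C)OB(OC1(C)C)B1OC(C)(C)C(C)(C)O1
Why: Miyaura borylation of the aryl bromide, in which KOAc is too weak a base to harm the ester or to open the pyranone.

Step 6
Reactants: 10 pinacol boronate of the pyranone ester; 3 8-iodo-5,7,4′-tri-O-benzylapigenin
Product: 12 6-[4-methoxy-3-(5,7,4′-tri-O-benzylapigenin-8-yl)phenyl]-4-oxo-4H-pyran-2-carboxylic acid, via biaryl ester 11 (not isolated)
Conditions: Pd(OAc)2, SPhos, K2CO3, dioxane/H2O, 80 °C; then LiOH, rt; then 1 M HCl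
Reagents that add atoms: lithium hydroxide, [Li+].[OH-]
Why: Suzuki–Miyaura coupling in the polarity proven for 3′–8″-linked biflavones (8-iodoflavone plus ring B boronate) with a bulky biarylphosphine for the tri-ortho-substituted axis, and, since the activated ester would be partly hydrolysed by the aqueous base anyway, saponification is completed in the same flask and acidification recloses any opened pyranone.

Step 7
Reactants: 12 biaryl pyranone carboxylic acid
Product: 14 2-(diazoacetyl)-6-[4-methoxy-3-(5,7,4′-tri-O-benzylapigenin-8-yl)phenyl]-4H-pyran-4-one, via acid chloride 13 (not isolated)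
Conditions: Me2C=C(Cl)NMe2, CH2Cl2, 0 °C to rt; then CH2N2 (1.2 equiv), Et3N, Et2O/CH2Cl2, −20 to 0 °C
Reagents that add atoms: diazomethane, C=[N+]=[N-]; 1-chloro-N,N,2-trimethylprop-1-en-1-amine, CC(C)=C(Cl)N(C)C (chlorine of 13 only)
Why: Acylation of diazomethane by an acid chloride (first stage of the Arndt–Eistert sequence), in which the neutral chloroenamine spares the benzyl ethers and the basic flavone carbonyl, the acid chloride has no α-hydrogen that Et3N could remove, and Et3N as HCl trap allows a near-stoichiometric charge of diazomethane so that no free dipole is left to add to the C2=C3 bond of the pyranone.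

Step 8
Reactants: 15 chloroacetaldehyde dimethyl acetal
Product: 17 1-methoxypropyne, via sodium methoxyacetylide 16 (not isolated)
Conditions: NaNH2 (3 equiv), NH3(l), −33 °C; then MeI, −33 °C; water, pentane, fractional distillation
Reagents that add atoms: iodomethane, CI
Why: Two successive base-induced eliminations (methanol, then HCl) and deprotonation give the alkynyl anion, the standard preparation of alkoxyacetylides from chloroacetals, and SN2 methylation at carbon then gives the volatile ynol ether.

Step 9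
Reactants: 14 pyranonyl diazomethyl ketone; 17 1-methoxypropyne
Product: 22 5″,7″,4‴-tri-O-benzyl Taiwanhomoflavone A (free 5-OH), via pyranonylketene 18 (not isolated), via cyclobutenone 19 (not isolated), via dienylketene 20 (not isolated), via keto tautomer 21 (not isolated)
Conditions: 17 (4 equiv), ClCH2CH2Cl, degassed, blue LED (about 440 nm), 20 °C; then PhMe, 110 °C
Reagents that add atoms: none
Why: Proposed new method: blue light, absorbed only by the diazoketone and not by the flavone or pyranone chromophores, expels N2 and the pyranon-2-yl group shifts to the diazo carbon (Wolff rearrangement, new C8–C8a bond) to give ketene 18, whose carbonyl carbon is attacked by the methyl-bearing carbon of 17, so that the [2+2] cycloaddition (new C5–C6 and C7–C8 bonds) gives cyclobutenone 19. Heating opens 19 by a reversible 4π electrocyclic reaction that cuts the old C5–C8 bond, and only dienylketene 20, with the pyranonyl group turned inward, goes on, closing ring A by a thermal disrotatory 6π electrocyclisation of the ketene carbon onto C3 of the pyranone (new C5–C4a bond), after which C4a–H of 21, flanked by two carbonyl groups, enolises irreversibly to the chelated C5 phenol. The closest known reaction type is the Danheiser benzannulation in its diazoketone form, established for aryl, heteroaryl and alkenyl diazomethyl ketones with alkoxy-, silyloxy- and aminoalkynes, whereas the C2=C3 bond of a 4-pyranone has not yet served as the vinyl unit. It should serve because C3 is the enol-ether β-carbon of O1–C2=C3, the nucleophilic site of a 4-pyranone, which matches the electrophilic ketene carbon, and because less aromatic stabilisation is given up than with benzene or thiophene. The one selectivity needed is the orientation of the [2+2] step, secured by the oxygen-induced polarisation of 17, which puts CH3 at C6 between OH and OCH3, while the ring closure has no second site since the other neighbour of C2 is the ring oxygen. No stereocentre survives (C4 of 19 and C4a of 21 are transient and racemic), all other phenols are benzylated so that nothing intercepts the ketene, and a methoxyalkyne cannot lose an alkene by the retro-ene path that limits ethoxyalkynes on heating.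

Step 10
Reactants: 22 5″,7″,4‴-tri-O-benzyl Taiwanhomoflavone A
Product: 23 Taiwanhomoflavone A
Conditions: H2 (1 atm), Pd/C (10 wt %), THF/MeOH, rt
Reagents that add atoms: none
Why: Catalytic hydrogenolysis of the three aryl benzyl ethers, a routine last step in flavone synthesis that leaves both methyl ethers untouched and is stopped after uptake of three equivalents of H2, well before the slower reduction of the C2=C3 bonds.

Compound list
1 | apigenin | O=c1cc(-c2ccc(O)cc2)oc2cc(O)cc(O)c12 | starting material
2 | 5,7,4′-tri-O-benzylapigenin | O=c1cc(-c2ccc(OCc3ccccc3)cc2)oc2cc(OCc3ccccc3)cc(OCc3ccccc3)c12 | intermediate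
3 | 8-iodo-5,7,4′-tri-O-benzylapigenin | O=c1cc(-c2ccc(OCc3ccccc3)cc2)oc2c(I)c(OCc3ccccc3)cc(OCc3ccccc3)c12 | intermediate
4 | 3-bromo-4-methoxyacetophenone | CC(=O)c1ccc(OC)c(Br)c1 | starting material
5 | ethyl acetate | CCOC(C)=O | starting material
6 | 1-(3-bromo-4-methoxyphenyl)butane-1,3-dione | CC(=O)CC(=O)c1ccc(OC)c(Br)c1 | intermediate
7 | diethyl oxalate | CCOC(=O)C(=O)OCC | starting material
8 | ethyl 6-(3-bromo-4-methoxyphenyl)-2,4,6-trioxohexanoate (not isolated) | CCOC(=O)C(=O)CC(=O)CC(=O)c1ccc(OC)c(Br)c1 | intermediate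
9 | ethyl 6-(3-bromo-4-methoxyphenyl)-4-oxo-4H-pyran-2-carboxylate | CCOC(=O)c1cc(=O)cc(-c2ccc(OC)c(Br)c2)o1 | intermediate
10 | ethyl 6-[4-methoxy-3-(4,4,5,5-tetramethyl-1,3,2-dioxaborolan-2-yl)phenyl]-4-oxo-4H-pyran-2-carboxylate | CCOC(=O)c1cc(=O)cc(-c2ccc(OC)c(B3OC(C)(C)C(C)(C)O3)c2)o1 | intermediate
11 | ethyl 6-[4-methoxy-3-(5,7,4′-tri-O-benzylapigenin-8-yl)phenyl]-4-oxo-4H-pyran-2-carboxylate (not isolated) | CCOC(=O)c1cc(=O)cc(-c2ccc(OC)c(-c3c(OCc4ccccc4)cc(OCc4ccccc4)c4c(=O)cc(-c5ccc(OCc6ccccc6)cc5)oc34)c2)o1 | intermediate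
12 | 6-[4-methoxy-3-(5,7,4′-tri-O-benzylapigenin-8-yl)phenyl]-4-oxo-4H-pyran-2-carboxylic acid | OC(=O)c1cc(=O)cc(-c2ccc(OC)c(-c3c(OCc4ccccc4)cc(OCc4ccccc4)c4c(=O)cc(-c5ccc(OCc6ccccc6)cc5)oc34)c2)o1 | intermediate
13 | 6-[4-methoxy-3-(5,7,4′-tri-O-benzylapigenin-8-yl)phenyl]-4-oxo-4H-pyran-2-carbonyl chloride (not isolated) | ClC(=O)c1cc(=O)cc(-c2ccc(OC)c(-c3c(OCc4ccccc4)cc(OCc4ccccc4)c4c(=O)cc(-c5ccc(OCc6ccccc6)cc5)oc34)c2)o1 | intermediate
14 | 2-(diazoacetyl)-6-[4-methoxy-3-(5,7,4′-tri-O-benzylapigenin-8-yl)phenyl]-4H-pyran-4-one | [N-]=[N+]=CC(=O)c1cc(=O)cc(-c2ccc(OC)c(-c3c(OCc4ccccc4)cc(OCc4ccccc4)c4c(=O)cc(-c5ccc(OCc6ccccc6)cc5)oc34)c2)o1 | intermediate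
15 | chloroacetaldehyde dimethyl acetal (2-chloro-1,1-dimethoxyethane) | COC(CCl)OC | starting material
16 | sodium methoxyacetylide (not isolated) | [Na+].[C-]#COC | intermediate
17 | 1-methoxypropyne | CC#COC | intermediate
18 | (6-aryl-4-oxo-4H-pyran-2-yl)ketene, aryl as in 14 (not isolated) | O=C=Cc1cc(=O)cc(-c2ccc(OC)c(-c3c(OCc4ccccc4)cc(OCc4ccccc4)c4c(=O)cc(-c5ccc(OCc6ccccc6)cc5)oc34)c2)o1 | intermediate
19 | 4-(6-aryl-4-oxo-4H-pyran-2-yl)-3-methoxy-2-methylcyclobut-2-en-1-one, racemic at C4 (not isolated) | COC1=C(C)C(=O)C1c1cc(=O)cc(-c2ccc(OC)c(-c3c(OCc4ccccc4)cc(OCc4ccccc4)c4c(=O)cc(-c5ccc(OCc6ccccc6)cc5)oc34)c2)o1 | intermediate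
20 | (3E)-4-(6-aryl-4-oxo-4H-pyran-2-yl)-3-methoxy-2-methylbuta-1,3-dien-1-one, pyranonyl cis to the ketene carbon chain (not isolated) | O=C=C(C)/C(OC)=C\c1cc(=O)cc(-c2ccc(OC)c(-c3c(OCc4ccccc4)cc(OCc4ccccc4)c4c(=O)cc(-c5ccc(OCc6ccccc6)cc5)oc34)c2)o1 | intermediate
21 | 2-aryl-7-methoxy-6-methyl-4aH-chromene-4,5-dione, keto tautomer of 22, racemic at C4a (not isolated) | COC1=C(C)C(=O)C2C(=O)C=C(-c3ccc(OC)c(-c4c(OCc5ccccc5)cc(OCc5ccccc5)c5c(=O)cc(-c6ccc(OCc7ccccc7)cc6)oc45)c3)OC2=C1 | intermediate
22 | 5″,7″,4‴-tri-O-benzyl Taiwanhomoflavone A (5-OH free) | COc1ccc(-c2cc(=O)c3c(O)c(C)c(OC)cc3o2)cc1-c1c(OCc2ccccc2)cc(OCc2ccccc2)c2c(=O)cc(-c3ccc(OCc4ccccc4)cc3)oc12 | intermediate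
23 | Taiwanhomoflavone A | COc1ccc(-c2cc(=O)c3c(O)c(C)c(OC)cc3o2)cc1-c1c(O)cc(O)c2c(=O)cc(-c3ccc(O)cc3)oc12 | target

Total step count: 10.
Longest linear sequence: 7 steps (steps 3, 4, 5, 6, 7, 9 and 10, from 4 to 23).

Steps most likely to fail

1. Step 9.
- **What may go wrong:** The ketene may be lost to dimerisation or to traces of water before it meets the alkyne. The cascade may also stall after the [2+2] stage if the 6π closure onto the cross-conjugated pyranone is too slow at temperatures the material tolerates.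
- **Fallback:** This uses known chemistry, with ring A taken from a preformed arene. It sets out from iodide 3 and comes back at 22.
- 3,5-Dimethoxy-4-methylphenol has two equivalent free ortho positions. It is C-acetylated (Ac2O, BF3·OEt2, 90 °C) to 1-(6-hydroxy-2,4-dimethoxy-3-methylphenyl)ethanone F1.
- Claisen–Schmidt condensation with 3-bromo-4-methoxybenzaldehyde (KOH, EtOH) should give the (E)-chalcone F2.
- Catalytic I2 in DMSO at 130 °C closes and dehydrogenates it to 3′-bromo-5,7,4′-trimethoxy-6-methylflavone F3. The methyl group can only end at C6, because the oxygen next to it is blocked as a methyl ether.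
- BCl3 (CH2Cl2, −78 to 0 °C) removes only the chelating 5-O-methyl group, giving 3′-bromo-5-hydroxy-7,4′-dimethoxy-6-methylflavone F4.
- Miyaura borylation as in step 5 gives the pinacol boronate F5.
- Suzuki–Miyaura coupling of F5 with 3 under the first conditions of step 6 gives 22.

2. Step 7.
- **What may go wrong:** Dipolar cycloaddition of diazomethane to the doubly activated C2=C3 bond of the pyranone may compete with acylation. Capture of the diazoketone by HCl may also erode the product.
- **Fallback:** This avoids any diazoalkane. It sets out from acid 12 and comes back at 14.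
- Coupling of 12 with Meldrum's acid (EDC·HCl, DMAP, CH2Cl2) gives the acyl Meldrum's acid F6.
- Heating in aqueous acetic acid hydrolyses and doubly decarboxylates it to the methyl ketone F7.
- LiN(SiMe3)2 (THF, −78 °C) followed by CF3CO2CH2CF3 gives the trifluoroacetyl diketone F8, which is used crude.
- Detrifluoroacetylative diazo transfer (MsN3, Et3N, H2O, MeCN, rt) then gives 14.

3. Step 6.
- **What may go wrong:** Protodeboronation of the ortho-methoxy boronate may outrun the slow coupling at the crowded C8 position. Hot aqueous base may also open the pyranone and degrade it by retro-Claisen cleavage.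
- **Fallback:** This uses tin in place of boron and no aqueous base. It sets out from bromide 9 and comes back at ester 11, which is then isolated and saponified as in the second part of step 6.
- Stannylation of 9 ((Me3Sn)2, Pd(PPh3)4, toluene, 100 °C) gives the aryl trimethylstannane F9.
- Stille coupling of F9 with 3 (Pd(PPh3)4, CuI, CsF, DMF, 50 °C) gives 11.

Further compounds
F1 | step 9 | 1-(6-hydroxy-2,4-dimethoxy-3-methylphenyl)ethanone | CC(=O)c1c(O)cc(OC)c(C)c1OC
F2 | step 9 | (E)-3-(3-bromo-4-methoxyphenyl)-1-(6-hydroxy-2,4-dimethoxy-3-methylphenyl)prop-2-en-1-one | COc1ccc(/C=C/C(=O)c2c(O)cc(OC)c(C)c2OC)cc1Br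
F3 | step 9 | 3′-bromo-5,7,4′-trimethoxy-6-methylflavone | COc1ccc(-c2cc(=O)c3c(OC)c(C)c(OC)cc3o2)cc1Br
F4 | step 9 | 3′-bromo-5-hydroxy-7,4′-dimethoxy-6-methylflavone | COc1ccc(-c2cc(=O)c3c(O)c(C)c(OC)cc3o2)cc1Br
F5 | step 9 | 5-hydroxy-7,4′-dimethoxy-6-methyl-3′-(4,4,5,5-tetramethyl-1,3,2-dioxaborolan-2-yl)flavone | COc1ccc(-c2cc(=O)c3c(O)c(C)c(OC)cc3o2)cc1B1OC(C)(C)C(C)(C)O1
F6 | step 7 | 5-{hydroxy[6-aryl-4-oxo-4H-pyran-2-yl]methylidene}-2,2-dimethyl-1,3-dioxane-4,6-dione, aryl as in 12 | CC1(C)OC(=O)C(=C(O)c2cc(=O)cc(-c3ccc(OC)c(-c4c(OCc5ccccc5)cc(OCc5ccccc5)c5c(=O)cc(-c6ccc(OCc7ccccc7)cc6)oc45)c3)o2)C(=O)O1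
F7 | step 7 | 2-acetyl-6-[4-methoxy-3-(5,7,4′-tri-O-benzylapigenin-8-yl)phenyl]-4H-pyran-4-one | CC(=O)c1cc(=O)cc(-c2ccc(OC)c(-c3c(OCc4ccccc4)cc(OCc4ccccc4)c4c(=O)cc(-c5ccc(OCc6ccccc6)cc5)oc34)c2)o1
F8 | step 7 | 4,4,4-trifluoro-1-{6-aryl-4-oxo-4H-pyran-2-yl}butane-1,3-dione, aryl as in 12 | FC(F)(F)C(=O)CC(=O)c1cc(=O)cc(-c2ccc(OC)c(-c3c(OCc4ccccc4)cc(OCc4ccccc4)c4c(=O)cc(-c5ccc(OCc6ccccc6)cc5)oc34)c2)o1
F9 | step 6 | ethyl 6-[4-methoxy-3-(trimethylstannyl)phenyl]-4-oxo-4H-pyran-2-carboxylate | CCOC(=O)c1cc(=O)cc(-c2ccc(OC)c([Sn](C)(C)C)c2)o1
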